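The readings were generated by integration from invented constants, noise included.

Which of alder and birch ends with the longer chains, and how long are they on average?

- which of the two ends with the longer chains by the average number of monomer units in a chain (chains begun, living or dead) ("neither" if they lie within 10%) (alder / birch / neither)
- average number of monomer units in a chain (chains begun, living or dead) at the end, alder
- average number of monomer units in a chain (chains begun, living or dead) at the end, birch

| flask | free monomer | initiator | impurity | remark | time |
|---|---|---|---|---|---|
| green | 0.38 M | 15 mM | 4.2 mM | run made earlier |  |
| ochre | 0.63 M | 15 mM | 4.2 mM | run made earlier |  |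
| violet | 1.3 M | 15 mM | 4.2 mM | run made earlier |  |
| alder | 0.30 M | 15 mM | 4.2 mM |  | 10 h |
| birch | 1.2 M | 15 mM | 4.2 mM |  | 10 h |

| run | time / h | monomer in chains / % |
|---|---|---|
| green | 0.417 | 73.7 |
| green | 1.00 | 76.4 |
| green | 2.00 | 74.2 |
| green | 5.00 | 73.5 |
| ochre | 0.667 | 84.3 |
| ochre | 2.00 | 84.7 |
| ochre | 3.00 | 84.4 |
| ochre | 5.00 | 83.8 |
| violet | 1.33 | 93.8 |
| violet | 2.50 | 90.8 |
| violet | 4.00 | 94.3 |
| violet | 5.00 | 91.9 |

(readings scatter by 1 percentage point)

- a species is counted by the free monomer in it: one homo dimer counts as two
- the average divides the monomer in chains by the number of chains begun, living and dead together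
- the numbers in the tables scatter by 1 percentage point (one standard deviation)
- candidate steps: free monomer + initiator -> living end + monomer in chains; free monomer + living end -> monomer in chains + living end; 2 free monomer -> homo dimer; monomer in chains + living end -> free monomer + living end; initiator + impurity -> spent initiator
- the earlier runs do not show the number of chains; that part of a forecast is a guess

I turn the settings one at a time. Time comes first: by hand, a flask still converting gains with the hours, but the green run reads 73.7% at 0.417 h and 73.5% at 5.00 h, a step smaller than the scatter. So I expect no gain from the 10 h of alder and birch.

Next comes the charge of free monomer. By hand, a fixed share might react, but the last readings rise from 73.5% in green to 91.9% in violet. What holds still in these readings is the amount not in chains, the charge times the mean part not in chains, which I read as c(free monomer) left over, with any homo dimer counted in it: 0.0971 M in green, 0.0989 M in ochre and 0.0949 M in violet. Their mean, 0.0970 M, is what I carry: the floor, the c(free monomer) at which green, ochre and violet stop gaining monomer in chains, known in the field as the equilibrium monomer concentration. It takes 32.3% of alder's charge but 8.08% of birch's, which by my reckoning leaves 0.203 M and 1.10 M in chains.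

Initiator and impurity last: green, ochre and violet share the same charges of both, so the number of chains is a guess. I take each impurity to remove one initiator, which leaves 10.8 mM of chains by my guess. The average is then the monomer in chains over the chains: 18.8 for alder and 102 for birch.

The forecast, reading “propagation balanced by depropagation”, says birch, with 18.8 for alder and 102 for birch.

The flask gives birch, with 18.2 for alder and 101 for birch.

    free monomer + initiator → living end + monomer in chains (k = 1.50 L mol⁻¹ min⁻¹)
    free monomer + living end → monomer in chains + living end, rate k2*[living end]*[free monomer] (k = 18.0 L mol⁻¹ min⁻¹)
    2 free monomer → homo dimer (k = 7.70 × 10⁻⁴ L mol⁻¹ min⁻¹)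
    monomer in chains + living end → free monomer + living end, rate k4*[living end] as long as [monomer in chains] is above zero (k = 1.70 min⁻¹)
    initiator + impurity → spent initiator (k = 1600 L mol⁻¹ min⁻¹)

Alder's average sinks from 18.9 at 1.00 h to 18.2 at 10 h, when its homo dimer stands at 2.96% of the charge. The floor serves on a neighbour, birch with 0.0071 M of impurity: the same 1.10 M in chains over 7.90 mM of chains gives 140, and that flask ends at 138.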